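**Retrosynthetic overview**
1. The aldehyde is carried at the amide oxidation level. The target comes from the (R)-configured N,N-diphenylamide by one chemoselective amide-to-aldehyde reduction in the last step.
2. Key disconnection: the bond between the stereocentre and the first CH2 of the heptamethylene tether. It is made by a nickel-catalysed stereoconvergent alkyl–alkyl Suzuki–Miyaura coupling of racemic 4-chloro-N,N-diphenyloctanamide with the B-alkyl-9-BBN formed in the flask from a terminal alkene.
3. Enabling feature: the stereocentre is C4, the γ-carbon of the C1 aldehyde carbonyl. As Ph2N–C1(=O), the oxygen can reach nickel bound at C4 through a six-membered chelate (Ni, C4, C3, C2, C1, O), the only handle that distinguishes three otherwise plain alkyl arms. The planar C4 radical erases the configuration of the racemic chloride.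
4. The chloroamide comes from racemic γ-octalactone (SOCl2, then Ph2NH). The alkene partner comes from furan by two successive α-metalations: alkylation with 7-bromohept-1-ene, then zinc/nickel coupling with methyl bromoacetate.
5. No ring is formed. The furan ring is bought, and the lactone ring is a temporary ring that is opened before the key step.

Key step: step 4

The enantiomer of the diamine ligand that gives the (R)-product is chosen from the sense of induction found on the first run, and both ligand enantiomers are equally available.

**Step 1**
Reactants: 1 furan; 2 7-bromohept-1-ene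
Product: 4 2-(hept-6-en-1-yl)furan, via 2-furyllithium 3 (not isolated)
Conditions: n-BuLi, THF, −78 → 0 °C; then 2, DMPU, 0 °C → rt
Reagents that add atoms: none
Why: α-Lithiation of furan followed by SN2 alkylation of 2-furyllithium with a primary bromide is the standard entry to 2-alkylfurans; the remote terminal alkene is inert and no stereocentre is formed.

**Step 2**
Reactants: 4 2-(hept-6-en-1-yl)furan
Product: 7 methyl 2-[5-(hept-6-en-1-yl)furan-2-yl]acetate, via 5-lithiated furan 5 (not isolated), via furylzinc chloride 6 (not isolated)
Conditions: n-BuLi, THF, 0 °C → rt; ZnCl2, THF, 0 °C; BrCH2CO2Me, Ni(acac)2 (5 mol %), PPh3 (5 mol %), THF/NMP, rt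
Reagents that add atoms: methyl bromoacetate, COC(=O)CBr
Why: The only free α-position (C5) is lithiated, transmetalation to zinc makes the carbanion compatible with an ester, and the nickel-catalysed Negishi-type coupling of (hetero)arylzinc chlorides with bromoacetates gives arylacetic esters directly; no stereocentre is formed.

**Step 3**
Reactants: 8 γ-octalactone (racemic 5-butyloxolan-2-one)
Product: 10 rac-4-chloro-N,N-diphenyloctanamide, via 4-chlorooctanoyl chloride 9 (not isolated)
Conditions: SOCl2, ZnCl2 (cat.), neat, 60 °C, then evaporation; Ph2NH, toluene, reflux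
Reagents that add atoms: thionyl chloride, O=S(Cl)Cl; diphenylamine, c1ccc(Nc2ccccc2)cc1
Why: Lewis-acid-catalysed ring opening of a γ-lactone with thionyl chloride gives the γ-chloro acid chloride, and N-acylation of the weakly basic diphenylamine proceeds in hot toluene with loss of HCl; C4 is racemic by design because the next step is stereoconvergent.

**Step 4**
Reactants: 7 methyl 2-[5-(hept-6-en-1-yl)furan-2-yl]acetate; 10 rac-4-chloro-N,N-diphenyloctanamide
Product: 13 (4R)-4-butyl-11-[5-(2-methoxy-2-oxoethyl)furan-2-yl]-N,N-diphenylundecanamide, via B-alkyl-9-BBN 11 (not isolated), via potassium hexyloxyborate 12 (not isolated)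
Conditions: 7 (1.8 equiv), 9-BBN dimer (0.9 equiv), i-Pr2O, 60 °C; KOt-Bu (1.4 equiv), n-hexanol (1.8 equiv), rt; then 10 (1.0 equiv), NiBr2·diglyme (10 mol %), C2-symmetric N,N'-dimethyl-1,2-diphenylethane-1,2-diamine (12 mol %, enantiomer selected for the 4R product), i-Pr2O, rt
Reagents that add atoms: none
Why: Anti-Markovnikov hydroboration of the terminal alkene of 7 with 9-BBN (ester and furan are left alone) makes the terminal carbon nucleophilic, and hexanolate converts 11 into borate 12, which hands its primary alkyl group to the diamine-ligated nickel. The alkylnickel(I) species abstracts chlorine from either enantiomer of 10 to give the same planar C4 radical, which is recaptured at nickel(II) and leaves by C(sp3)–C(sp3) reductive elimination from nickel(III), so both enantiomers of the racemate are funnelled into one product. The closest known reaction type is the nickel/chiral 1,2-diamine-catalysed stereoconvergent alkyl–alkyl Suzuki–Miyaura coupling of racemic unactivated γ-chloro N,N-diphenylamides with B-alkyl-9-BBN reagents, of which this is a direct application; no ring is closed. The new stereocentre C4 is controlled by the chiral ligand, because the amide oxygen binds nickel in a six-membered Ni–C4–C3–C2–C1–O chelate and so lets the catalyst tell the carbonyl-bearing arm from the n-butyl arm. The step needs face selectivity at a centre flanked by three alkyl arms (secured by the Ph2N–C=O group at the γ-distance), transfer of only the primary chain from boron (secured by the bridgehead B–C bonds of the 9-BBN cage), and survival of the methyl ester with its acidic CH2 (secured by keeping alkoxide below the amount of borane so that it stays bound in 12).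

**Step 5**
Reactants: 13 (4R)-4-butyl-11-[5-(2-methoxy-2-oxoethyl)furan-2-yl]-N,N-diphenylundecanamide
Product: 15 methyl 2-{5-[(8R)-8-(3-oxopropyl)dodecyl]furan-2-yl}acetate, via zirconated hemiaminal 14 (not isolated)
Conditions: Cp2Zr(H)Cl (1.5 equiv), THF, rt, short contact time; then H2O/silica gel
Reagents that add atoms: none
Why: Reduction of a tertiary amide with the Schwartz reagent (hydrozirconation of the C=O) stops at the zirconated hemiaminal 14, which releases the aldehyde only on aqueous work-up; esters and furans react much more slowly, the poor donor Ph2N disfavours iminium formation and over-reduction, and the non-enolisable γ-stereocentre is untouched.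

**Compound list**
1 | furan | c1ccoc1 | starting material
2 | 7-bromohept-1-ene | C=CCCCCCBr | starting material
3 | 2-furyllithium | [Li]c1ccco1 | intermediate
4 | 2-(hept-6-en-1-yl)furan | C=CCCCCCc1ccco1 | intermediate
5 | [5-(hept-6-en-1-yl)furan-2-yl]lithium | [Li]c1ccc(CCCCCC=C)o1 | intermediate
6 | [5-(hept-6-en-1-yl)furan-2-yl]zinc chloride | Cl[Zn]c1ccc(CCCCCC=C)o1 | intermediate
7 | methyl 2-[5-(hept-6-en-1-yl)furan-2-yl]acetate | C=CCCCCCc1ccc(CC(=O)OC)o1 | intermediate
8 | γ-octalactone (racemic 5-butyloxolan-2-one) | CCCCC1CCC(=O)O1 | starting material
9 | rac-4-chlorooctanoyl chloride | CCCCC(Cl)CCC(=O)Cl | intermediate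
10 | rac-4-chloro-N,N-diphenyloctanamide | CCCCC(Cl)CCC(=O)N(c1ccccc1)c1ccccc1 | intermediate
11 | methyl 2-{5-[7-(9-borabicyclo[3.3.1]nonan-9-yl)heptyl]furan-2-yl}acetate | COC(=O)Cc1ccc(CCCCCCCB2C3CCCC2CCC3)o1 | intermediate
12 | potassium B-hexyloxy borate of 11 | [K+].CCCCCCO[B-]1(CCCCCCCc2ccc(CC(=O)OC)o2)C2CCCC1CCC2 | intermediate
13 | (4R)-4-butyl-11-[5-(2-methoxy-2-oxoethyl)furan-2-yl]-N,N-diphenylundecanamide | CCCC[C@@H](CCC(=O)N(c1ccccc1)c1ccccc1)CCCCCCCc1ccc(CC(=O)OC)o1 | intermediate
14 | O-(chlorozirconocenyl) hemiaminal of 13 (Cp rings drawn η1 for the SMILES; hemiaminal carbon unassigned) | CCCC[C@@H](CCC(O[Zr](Cl)(C1C=CC=C1)C1C=CC=C1)N(c1ccccc1)c1ccccc1)CCCCCCCc1ccc(CC(=O)OC)o1 | intermediate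
15 | methyl 2-{5-[(8R)-8-(3-oxopropyl)dodecyl]furan-2-yl}acetate | CCCC[C@@H](CCC=O)CCCCCCCc1ccc(CC(=O)OC)o1 | target

**Total step count:** 5. **Longest linear sequence:** 4 (steps 1, 2, 4, 5).

**Steps most likely to fail**

Step 4. Three processes could go wrong:
- Alkoxide may leak from the borate and exchange or enolise the methyl ester.
- Capture of the C4 radical may be incompletely face-selective.
- β-Hydride elimination or hydrodechlorination may consume the chloride.

A small residue of the minor enantiomer could be removed at the stage of 13 on a chiral stationary phase, helped by the diphenylamide chromophore.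

The fallback sets out from 11 and comes back at 15, bypassing 13 and step 5. It makes the same C–C bond by a polar SN2′ substitution instead of a radical cross-coupling. Borane 11 is activated with KOMe, so that any ester exchange is degenerate. It is then joined under copper(I)/DTBM-SEGPHOS catalysis, in a γ-selective enantioselective allyl–alkyl substitution, with (Z)-1-chlorohept-2-ene F1. F1 is made from commercial (Z)-hept-2-en-1-ol with NCS/Me2S. This should give methyl 2-{5-[(8R)-8-ethenyldodecyl]furan-2-yl}acetate F2. Linear-selective rhodium/Xantphos hydroformylation (CO/H2, toluene) of the vinyl group then adds the aldehyde carbon and gives 15.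

Step 5. The weakly Lewis-basic diarylamide may be hydrozirconated sluggishly, so that attack at the methyl ester or further reduction of prematurely released aldehyde competes.

The fallback sets out from 13 and comes back at 15. It replaces the stoichiometric metal hydride by a catalytic hydrosilylation that passes through an isolable enamine. Vaska's complex (cat.) and 1,1,3,3-tetramethyldisiloxane in toluene at rt reduce N,N-diaryl amides selectively beside esters. This should give methyl 2-(5-{(8R)-8-[(2E)-3-(diphenylamino)prop-2-en-1-yl]dodecyl}furan-2-yl)acetate F3. Hydrolysis with dilute oxalic acid in THF/H2O, or on wet silica gel, then gives 15 under conditions mild enough for the 2,5-dialkylfuran.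

Step 2. Homocoupling of the furylzinc reagent, halogen–zinc exchange with the bromoacetate, or nickel-hydride migration of the terminal alkene may erode the coupling.

The fallback sets out from 2 and comes back at 7, with the polarity of the furan reversed. Zinc insertion into 2 (Zn dust, LiCl, THF) gives hept-6-en-1-ylzinc bromide F4. Commercial methyl 2-(furan-2-yl)acetate is brominated at C5 (NBS, DMF, 0 °C) to methyl 2-(5-bromofuran-2-yl)acetate F5. A palladium-catalysed sp3–sp2 Negishi coupling (Pd(OAc)2/SPhos, THF, rt) of F4 with F5 then gives 7.

**Further compounds**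
F1 | step 4 | (Z)-1-chlorohept-2-ene | CCCC/C=C\CCl
F2 | step 4 | methyl 2-{5-[(8R)-8-ethenyldodecyl]furan-2-yl}acetate | CCCC[C@@H](C=C)CCCCCCCc1ccc(CC(=O)OC)o1
F3 | step 5 | methyl 2-(5-{(8R)-8-[(2E)-3-(diphenylamino)prop-2-en-1-yl]dodecyl}furan-2-yl)acetate | CCCC[C@@H](C/C=C/N(c1ccccc1)c1ccccc1)CCCCCCCc1ccc(CC(=O)OC)o1
F4 | step 2 | hept-6-en-1-ylzinc bromide | C=CCCCCC[Zn]Br
F5 | step 2 | methyl 2-(5-bromofuran-2-yl)acetate | COC(=O)Cc1ccc(Br)o1
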